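The route rests on cutting two neighbouring bonds of ring A at once: O1–C7a of the dihydrofuran and C7–C(=O) of the cinnamoyl ketone, which lie ortho to each other next to the C6 methoxy group. A fluoroarene is turned into the C7–C7a aryne; the tethered secondary alkoxide closes the furan ring at C7a, and the C7 aryllithium left behind, held between O1 and the C6 oxygen, is acylated by a cinnamic Weinreb amide, all in one flask. The precursor is an S-configured 1-aryl-3-methylbutan-2-ol with a MOM-protected tertiary oxygen and a 2-fluoro-4-methoxy-6-(methoxymethoxy)phenyl ring, assembled from a chiral-pool epoxide and an ortho-lithiated fluoroarene.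

Key step: step 7

Remark on the chemistry: C2 of the target is S (CIP order O1 > CMe2OH > C3 > H). No bond to this carbon is made or broken after step 1 and the priority order stays the same throughout, so methyl (S)-glycidate carries the required configuration. All three hydroxyl groups travel as methoxymethyl (MOM) ethers so that one acid treatment ends the synthesis.

Step 1
Reactants: 1 methyl (S)-glycidate [methyl (2S)-oxirane-2-carboxylate]
Product: 3 2-[(2S)-oxiran-2-yl]propan-2-ol, via 1-[(2S)-oxiran-2-yl]ethan-1-one 2 (not isolated)
Conditions: MeMgCl (2.2 equiv), THF, −78 to −20 °C; aq NH4Cl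
Reagents that add atoms: methylmagnesium chloride, C[Mg]Cl
Why: Double Grignard addition to the ester (through the methyl ketone) should outrun attack on the epoxide at low temperature, the chloride reagent limits halohydrin formation, and the epoxide stereocentre is not involved, so the S configuration of the chiral pool is kept.

Step 2
Reactants: 3 2-[(2S)-oxiran-2-yl]propan-2-ol
Product: 4 (2S)-2-[2-(methoxymethoxy)propan-2-yl]oxirane
Conditions: MOMCl, i-Pr2NEt, DMAP (cat.), CH2Cl2, 0 to 35 °C
Reagents that add atoms: chloromethyl methyl ether, COCCl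
Why: O-Alkylation of the tertiary alcohol by the chloromethyl ether (MOM acetal formation) under amine base never forms a free alkoxide, so Payne rearrangement of the epoxy alcohol is avoided and the stereocentre is untouched.

Step 3
Reactants: 5 3-fluoro-5-methoxyphenol
Product: 6 1-fluoro-3-methoxy-5-(methoxymethoxy)benzene
Conditions: MOMCl, i-Pr2NEt, CH2Cl2, 0 °C to rt
Reagents that add atoms: chloromethyl methyl ether, COCCl
Why: Routine O-alkylation of a phenol to its MOM ether, which protects the oxygen and provides the chelating director for the next step.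

Step 4
Reactants: 6 1-fluoro-3-methoxy-5-(methoxymethoxy)benzene (1.3 equiv); 4 (2S)-2-[2-(methoxymethoxy)propan-2-yl]oxirane
Product: 8 (2S)-1-[2-fluoro-4-methoxy-6-(methoxymethoxy)phenyl]-3-(methoxymethoxy)-3-methylbutan-2-ol, via [2-fluoro-4-methoxy-6-(methoxymethoxy)phenyl]lithium 7 (not isolated)
Conditions: n-BuLi, THF, −78 °C; then 4, BF3·OEt2, −78 °C; H2O
Reagents that add atoms: none
Why: Directed ortho-metalation is expected at the one C–H that is both acidified by fluorine and reached by the chelating MOM ether, the ortho-fluoroaryllithium is held at −78 °C where LiF loss does not set in, and BF3-assisted SN2 opening of the epoxide at its CH2 terminus (the other carbon is shielded by the quaternary centre) leaves the S carbinol carbon untouched.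

Step 5
Reactants: 9 4-hydroxybenzaldehyde
Product: 10 4-(methoxymethoxy)benzaldehyde
Conditions: MOMCl, i-Pr2NEt, CH2Cl2, 0 °C to rt
Reagents that add atoms: chloromethyl methyl ether, COCCl
Why: Routine phenol O-alkylation; the MOM ether removes the acidic proton that would quench the aryllithium of the key step and falls off in the final acid step.

Step 6
Reactants: 10 4-(methoxymethoxy)benzaldehyde; 11 diethyl {2-[methoxy(methyl)amino]-2-oxoethyl}phosphonate
Product: 12 (2E)-N-methoxy-N-methyl-3-[4-(methoxymethoxy)phenyl]prop-2-enamide
Conditions: NaH, THF, 0 °C to rt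
Reagents that add atoms: none
Why: Horner–Wadsworth–Emmons olefination with a stabilised phosphonate anion should give the E-configured unsaturated Weinreb amide directly from the aryl aldehyde.

Step 7
Reactants: 8 (2S)-1-[2-fluoro-4-methoxy-6-(methoxymethoxy)phenyl]-3-(methoxymethoxy)-3-methylbutan-2-ol; 12 (2E)-N-methoxy-N-methyl-3-[4-(methoxymethoxy)phenyl]prop-2-enamide (1.3 equiv)
Product: 17 (2E)-1-[(2S)-6-methoxy-4-(methoxymethoxy)-2-[2-(methoxymethoxy)propan-2-yl]-2,3-dihydro-1-benzofuran-7-yl]-3-[4-(methoxymethoxy)phenyl]prop-2-en-1-one, via C7-lithiated fluoroarene lithium alkoxide 13 (not isolated), via C7–C7a aryne lithium alkoxide 14 (not isolated), via C7-lithiated dihydrobenzofuran 15 (not isolated), via lithium hemiaminal chelate 16 (not isolated)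
Conditions: n-BuLi (1.0 equiv), THF, −78 °C; lithium 2,2,6,6-tetramethylpiperidide (LiTMP, 1.3 equiv, from TMPH and n-BuLi), −78 to −30 °C; then 12, −78 to 0 °C; aq NH4Cl
Reagents that add atoms: none
Why: n-BuLi forms the lithium alkoxide, LiTMP then removes the C7 proton, the only ring hydrogen next to fluorine and the most acidic one (fluorine plus the C6 methoxy group), and on warming LiF is lost to give the C7–C7a aryne. The tethered alkoxide adds in the plane of the aryne at C7a, a 5-exo-dig closure that forms the dihydrofuran ring, and the aryllithium left at C7 adds to the Weinreb amide to give an N-methoxy chelate that releases the E-enone only on work-up, so over-addition is avoided. The closest known reaction type is the anionic aryne cyclisation of a tethered heteroatom nucleophile with electrophilic capture of the ring-closed aryllithium, joined here to the Weinreb ketone synthesis. No stereocentre is created: C2 keeps the S configuration of the carbinol because only its oxygen reacts and its C–O bond is never broken. The regiochemistry that the step needs (which aryne, which carbon takes oxygen, which takes the acyl group) is secured by the substrate: fluorine has a single ortho hydrogen, the three-atom tether can reach only C7a, and C7a is also the aryne carbon remote from the methoxy group, the position a 3-alkoxyaryne offers to nucleophiles, so the carbanion ends at C7 between two oxygens. Using butyllithium for the hydroxyl proton halves the amount of free amine, and a small excess of LiTMP with the lithiated species kept at or below −30 °C limits proton shuttling of lithium to C5 and attack of the base on the amide.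

Step 8
Reactants: 17 (2E)-1-[(2S)-6-methoxy-4-(methoxymethoxy)-2-[2-(methoxymethoxy)propan-2-yl]-2,3-dihydro-1-benzofuran-7-yl]-3-[4-(methoxymethoxy)phenyl]prop-2-en-1-one
Product: 18 (2E)-1-[(2S)-4-hydroxy-2-(2-hydroxypropan-2-yl)-6-methoxy-2,3-dihydro-1-benzofuran-7-yl]-3-(4-hydroxyphenyl)prop-2-en-1-one
Conditions: HCl (3 M, aq)/MeOH, 45 °C
Reagents that add atoms: none
Why: Acid-catalysed acetal exchange transfers all three MOM groups to methanol; the ketone has no free ortho hydroxyl (its neighbours are the C6 methoxy group and ring oxygen O1), so no flavanone closure can occur, and C2 is not involved.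

Compound list
1 | methyl (S)-glycidate [methyl (2S)-oxirane-2-carboxylate] | COC(=O)[C@@H]1CO1 | starting material
2 | 1-[(2S)-oxiran-2-yl]ethan-1-one | CC(=O)[C@@H]1CO1 | intermediate
3 | 2-[(2S)-oxiran-2-yl]propan-2-ol | CC(C)(O)[C@@H]1CO1 | intermediate
4 | (2S)-2-[2-(methoxymethoxy)propan-2-yl]oxirane | COCOC(C)(C)[C@@H]1CO1 | intermediate
5 | 3-fluoro-5-methoxyphenol | COc1cc(O)cc(F)c1 | starting material
6 | 1-fluoro-3-methoxy-5-(methoxymethoxy)benzene | COCOc1cc(F)cc(OC)c1 | intermediate
7 | [2-fluoro-4-methoxy-6-(methoxymethoxy)phenyl]lithium | [Li]c1c(F)cc(OC)cc1OCOC | intermediate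
8 | (2S)-1-[2-fluoro-4-methoxy-6-(methoxymethoxy)phenyl]-3-(methoxymethoxy)-3-methylbutan-2-ol | COCOc1cc(OC)cc(F)c1C[C@H](O)C(C)(C)OCOC | intermediate
9 | 4-hydroxybenzaldehyde | O=Cc1ccc(O)cc1 | starting material
10 | 4-(methoxymethoxy)benzaldehyde | COCOc1ccc(C=O)cc1 | intermediate
11 | diethyl {2-[methoxy(methyl)amino]-2-oxoethyl}phosphonate | CCOP(=O)(CC(=O)N(C)OC)OCC | starting material
12 | (2E)-N-methoxy-N-methyl-3-[4-(methoxymethoxy)phenyl]prop-2-enamide | CON(C)C(=O)/C=C/c1ccc(OCOC)cc1 | intermediate
13 | lithium (2S)-1-[2-fluoro-3-lithio-4-methoxy-6-(methoxymethoxy)phenyl]-3-(methoxymethoxy)-3-methylbutan-2-olate | COCOc1cc(OC)c([Li])c(F)c1C[C@H](O[Li])C(C)(C)OCOC | intermediate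
14 | lithium (2S)-1-[2,3-didehydro-4-methoxy-6-(methoxymethoxy)phenyl]-3-(methoxymethoxy)-3-methylbutan-2-olate (C7–C7a aryne) | COCOC1=C(C[C@H](O[Li])C(C)(C)OCOC)C#CC(OC)=C1 | intermediate
15 | [(2S)-6-methoxy-4-(methoxymethoxy)-2-[2-(methoxymethoxy)propan-2-yl]-2,3-dihydro-1-benzofuran-7-yl]lithium | COc1cc(OCOC)c2c(c1[Li])O[C@H](C(C)(C)OCOC)C2 | intermediate
16 | lithium (2E)-1-[(2S)-6-methoxy-4-(methoxymethoxy)-2-[2-(methoxymethoxy)propan-2-yl]-2,3-dihydro-1-benzofuran-7-yl]-1-[methoxy(methyl)amino]-3-[4-(methoxymethoxy)phenyl]prop-2-en-1-olate | COc1cc(OCOC)c2c(c1C(O[Li])(N(C)OC)/C=C/c1ccc(OCOC)cc1)O[C@H](C(C)(C)OCOC)C2 | intermediate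
17 | (2E)-1-[(2S)-6-methoxy-4-(methoxymethoxy)-2-[2-(methoxymethoxy)propan-2-yl]-2,3-dihydro-1-benzofuran-7-yl]-3-[4-(methoxymethoxy)phenyl]prop-2-en-1-one | COc1cc(OCOC)c2c(c1C(=O)/C=C/c1ccc(OCOC)cc1)O[C@H](C(C)(C)OCOC)C2 | intermediate
18 | (2E)-1-[(2S)-4-hydroxy-2-(2-hydroxypropan-2-yl)-6-methoxy-2,3-dihydro-1-benzofuran-7-yl]-3-(4-hydroxyphenyl)prop-2-en-1-one | COc1cc(O)c2c(c1C(=O)/C=C/c1ccc(O)cc1)O[C@H](C(C)(C)O)C2 | target

Total step count: 8.
Longest linear sequence: 5 steps (steps 1, 2, 4, 7, 8, from methyl (S)-glycidate).

Steps most likely to fail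

Step 7. During the warm period needed for LiF loss, the amine in the flask may shuttle a proton, so that lithium moves from C7 to C5 (between the methoxy and MOM-oxy groups) or is lost as a C–H bond. Residual LiTMP may also degrade the unsaturated amide. Either process would leave the acylation incomplete or misdirected. The fallback sets out from 8 and 12 and returns at 17. Compound 8 is deprotonated as before but held at −78 °C, where the C7-lithiated fluoroarene 13 keeps its fluorine, and 12 is added at that temperature with a cold quench. This should give the open-chain ketone (2E)-1-[2-fluoro-3-[(2S)-2-hydroxy-3-(methoxymethoxy)-3-methylbutyl]-6-methoxy-4-(methoxymethoxy)phenyl]-3-[4-(methoxymethoxy)phenyl]prop-2-en-1-one F1, in which fluorine now stands ortho to the carbonyl group. Cs2CO3 in DMF at 60 °C should then close O1–C7a by intramolecular nucleophilic aromatic substitution (addition–elimination, 5-exo-trig) to give 17, with no aryne involved.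

Step 4. Deprotonation may not stay confined to the C–H between fluorine and the MOM-oxy group. Competing metalation between the two ether oxygens, or between fluorine and methoxy, would carry the side chain to the wrong ring carbon and give regioisomeric carbinols. The fallback sets out from 5 and returns at 7, which is carried on to 8 as in step 4. Phenol 5 is acetylated (Ac2O, pyridine) to 3-fluoro-5-methoxyphenyl acetate F2, in which the methoxy group is the only strong donor. NBS in MeCN should brominate para to that methoxy group to give 2-bromo-3-fluoro-5-methoxyphenyl acetate F3. Methanolysis (K2CO3, MeOH) gives 2-bromo-3-fluoro-5-methoxyphenol F4, and MOMCl with i-Pr2NEt gives 2-bromo-1-fluoro-5-methoxy-3-(methoxymethoxy)benzene F5. Bromine–lithium exchange (n-BuLi, THF, −78 °C) then forms 7 at a position fixed by the halogen and not by relative C–H acidities.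

Step 8. The hindered tertiary acetal may cleave much more slowly than the two aryl acetals. Forcing the acid could then ionise the tertiary C–O bond (loss of water to the isopropenyl compound, or methyl ether formation) or add methanol to the enone. The fallback sets out from 17 and returns at 18 in two stages. Dilute HCl (0.5 M) in MeOH at 20 °C should remove only the two aryl MOM groups and give (2E)-1-[(2S)-4-hydroxy-6-methoxy-2-[2-(methoxymethoxy)propan-2-yl]-2,3-dihydro-1-benzofuran-7-yl]-3-(4-hydroxyphenyl)prop-2-en-1-one F6. Me2BBr (excess, CH2Cl2, −78 °C; then aq NaHCO3) should cleave the remaining aliphatic acetal by bromide attack at the acetal CH2 carbon, with no cation at the tertiary centre, to give 18.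

Further compounds
F1 | step 7 | (2E)-1-[2-fluoro-3-[(2S)-2-hydroxy-3-(methoxymethoxy)-3-methylbutyl]-6-methoxy-4-(methoxymethoxy)phenyl]-3-[4-(methoxymethoxy)phenyl]prop-2-en-1-one | COc1cc(OCOC)c(C[C@H](O)C(C)(C)OCOC)c(F)c1C(=O)/C=C/c1ccc(OCOC)cc1
F2 | step 4 | 3-fluoro-5-methoxyphenyl acetate | CC(=O)Oc1cc(F)cc(OC)c1
F3 | step 4 | 2-bromo-3-fluoro-5-methoxyphenyl acetate | CC(=O)Oc1cc(OC)cc(F)c1Br
F4 | step 4 | 2-bromo-3-fluoro-5-methoxyphenol | Oc1cc(OC)cc(F)c1Br
F5 | step 4 | 2-bromo-1-fluoro-5-methoxy-3-(methoxymethoxy)benzene | COCOc1cc(OC)cc(F)c1Br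
F6 | step 8 | (2E)-1-[(2S)-4-hydroxy-6-methoxy-2-[2-(methoxymethoxy)propan-2-yl]-2,3-dihydro-1-benzofuran-7-yl]-3-(4-hydroxyphenyl)prop-2-en-1-one | COc1cc(O)c2c(c1C(=O)/C=C/c1ccc(O)cc1)O[C@H](C(C)(C)OCOC)C2
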